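Locants: the upper flavan carries unprimed locants (ring A benzo, ring C pyran, ring B on C2); the lower flavan-3-ol carries primed locants (ring D benzo, ring F pyran, ring E on C2').

## Analysis of the target

The target (18) is a 4→8-linked biflavonoid: an upper 7,4'-dihydroxyflavan is bonded through C4 to C8' of a lower flavan-3-ol of the epiafzelechin type. There are four stereocentres in two isolated pairs: C2 (S) and C4 (S) in ring C, with the two aryl groups cis, and C2' (R) and C3' (R) in ring F, with aryl and hydroxyl cis. Ring D separates the pairs, so neither can steer the other. The molecule carries six phenols (sensitive to air and base once free), two benzylic aryl ether bonds (C2–O1 and C2'–O1', each next to a para-oxygenated aryl ring and therefore open to acid heterolysis and epimerisation), and a diarylmethine C4–C8' bond on a phloroglucinol nucleus. The difficulties are the unsymmetrical substitution of ring D, the 2,4-cis relationship in ring C (not the one expected when an arene attacks a flavan-4-yl cation), and the 2,3-cis relationship in ring F. The strategy rests on one feature: C4' is a methylene bonded to C4a', the only free ring-D carbon ortho to O1' once C8' is occupied, and it is flanked by the C3' carbinol. That is the pattern left when an arene opens a terminal epoxide at its CH2 carbon, so ring F can be closed last by a C–C bond formation that creates no stereocentre.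

## Retrosynthetic reasoning

**Protecting groups (18 ⇐ 17 ⇐ 16).** The five phenols of rings A, B and D are masked as benzyl ethers, which keep the rings electron-rich and fall in one neutral hydrogenolysis. The ring-E phenol is masked as a pivalate: an acyloxy group is a much weaker donor than an alkoxy group, so the benzylic carbon C2' is protected against ionisation in every acid- or SN1-prone step. The pivalate is removed from 16 by mild methanolysis while the other phenols are still benzylated (17).

**C4'–C4a' (16 ⇐ 15).** Cutting this bond opens ring F to an aryl ether carrying a terminal epoxide. It is the best place to cut because the forward reaction, an intramolecular epoxy-arene Friedel–Crafts alkylation, has only one ring-D position it can use, breaks no bond at a stereocentre, and leaves the C3' oxygen as the free hydroxyl. All four stereocentres are therefore fixed before the ring closure. The forward step must open the epoxide at CH2 faster than any benzylic C–O bond ionises.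

**O1'–C2' (15 ⇐ 10 + 14).** The aryl ether is cut at the benzylic carbon, giving phenol 10 and epoxy alcohol 14. A Mitsunobu substitution joins them with inversion, so the erythro (anti) epoxy alcohol 14 delivers the 2',3'-cis series. Using the intact epoxy alcohol avoids any diol protection, deprotection and epoxide re-formation after the coupling, and the precursor 15 is reached in one step from the two fragments.

**Epoxy alcohol (14 ⇐ 13 ⇐ 12 ⇐ 11).** The erythro epoxy alcohol is the direct product of a tartrate-controlled epoxidation of the racemic aryl vinyl carbinol 13 run as a kinetic resolution. One operation sets the epoxide carbon and selects the carbinol configuration. Carbinol 13 comes from aldehyde 12 by vinyl addition, and 12 from 11 by acylation.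

**C4–H (10 ⇐ 9 ⇐ 8).** The 2,4-cis relationship is not made by attaching ring D to a flavan-4-yl cation: axial attack on that cation would place the new aryl group axial, that is trans to the 2-aryl group. The order is reversed. Ring D is already on C4 in the 2H-chromene 8, and the last substituent to arrive is hydrogen. Axial delivery of hydride to the planar C4 cation leaves ring D equatorial and cis to ring B (9). Removing the one acetal protecting group then frees the single ring-D phenol needed for the ether (10).

**C4–C8' (8 ⇐ 3 + 5; 3 ⇐ 2 ⇐ 1; 5 ⇐ 4).** The aryl–alkenyl bond is cut to the enol triflate 3 and the arene 5. The triflate derives from the chiral-pool flavanone 1 through its dibenzyl ether 2, so C2 is bought rather than made. In 5 the methoxymethyl group does two jobs: it directs lithiation to the carbon next to it (via 6 and 7), which fixes the ring-D regiochemistry, and it marks the one oxygen that becomes O1'. Arene 5 comes from the symmetrical phenol 4.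

## Alternatives that were turned down

**Alternative 1:** Ring D is not bought as a phloroglucinol but built on C4 of the upper flavan by a benzannulation.
- Disconnection: three ring-D bonds, back to 3-(benzyloxy)cyclobut-2-en-1-one (A2) and the flavan-4-yl silyloxyalkyne A3.
- Forward key step: heating opens A2 to a vinylketene, which adds to the electron-rich alkyne of A3; the new cyclobutenone opens to a dienylketene, closes by 6π electrocyclisation and tautomerises to phenol A1.
- For: ring D emerges with its three oxygens fully differentiated (free hydroxyl next to the flavanyl carbon, silyl ether on the other side, benzyl ether para) and with no regiochemical question. On this point it is stronger than the chosen route, which needs a directing group and a lithiation to tell the oxygens apart.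
- Against: it makes only the phenol. Ring F, C2' and C3' must still be built afterwards by the same etherification and ring closure, so a second demanding step is added rather than one replaced. A3 needs an alkynyl group cis to the 2-aryl group at C4, and alkynyl addition to the flavan-4-yl cation has the same trans bias as arylation. The propargylic, benzylic C4–H of A3 must also survive the strongly basic chemistry that makes a silyloxyalkyne and the hot annulation without epimerising or isomerising to an allene. The silyl ether at C7' is a weaker donor than a benzyl ether for the later Friedel–Crafts step and needs its own deprotection.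
- Comparison: the chosen route reaches the analogous phenol 10 by cross-coupling and sets C4 afterwards by hydride delivery, where stereoelectronic and thermodynamic preferences both point to cis.

**Alternative 2:** Ring C is formed by a hetero-Diels–Alder reaction.
- Disconnection: O1–C2 and C3–C4, back to 4-benzyloxystyrene (A5) and the diaryl carbinol A6, whose carbinol carbon carries the complete protected lower unit.
- Forward key step: a chiral Brønsted acid dehydrates A6 to the ring-A ortho-quinone methide, and A5 adds across it to give A4 with C2 and C4 cis.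
- For: it is the most convergent plan. Ring C and both of its stereocentres are made in one step, the cis relationship is the natural outcome of the cycloaddition, and the lower unit is a protected epiafzelechin. On step count and convergence it is stronger than the chosen route.
- Against: the absolute sense at C2/C4 must be set relative to the fixed C2'/C3' of A6. Catalyst control of such cycloadditions relies on organising the dienophile, and A5 offers no hydrogen-bonding handle. The quinone methide carbon bears a di-ortho-substituted aryl group that is twisted out of conjugation and passes on a substrate bias of unknown sense. The likely result is a pair of diastereomers that differ only in the relationship between the two units, which are hard to separate and to assign.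
- Comparison: the chosen strategy takes C2 from the chiral pool, derives C4 from it, and sets C2'/C3' by a reagent-controlled epoxidation and an SN2 inversion. Each centre rests on a separately predictable event, at the cost of a longer sequence.

**Alternative 3:** Ring C is closed by a cationic Friedel–Crafts reaction at C4–C4a.
- Disconnection: C4–C4a, back to the open-chain carbinol A8, in which C2 is already a chiral 3-benzyloxyphenyl ether.
- Forward key step: a Lewis acid ionises the carbinol next to ring D, and the tethered aryl ether attacks through the carbon para to its benzyloxy group, giving A7.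
- For: the cation is strongly stabilised by ring D, so activation is mild. A chair-like closure with both aryl groups equatorial should give the 2,4-cis product, so C4 is set in the ring-forming event. This is comparable in plausibility to the hydride delivery of the chosen route and saves the separate reduction.
- Against: in A8 the C2 stereocentre is an open-chain para-alkoxybenzyl aryl ether. The acid that ionises the carbinol can also ionise this ether, and with no ring to re-close it the phenol is lost or C2 is scrambled. The C4 cation can also lose a proton to a styrene or be attacked at the other ortho position of the ether to give the 5-oxygenated regioisomer. Assembling A8 requires a carbon chain at C8' of a finished flavan-3-ol and a hindered ether formation, a long linear sequence on the most valuable fragment.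
- Comparison: in the chosen strategy the ring closure creates no stereocentre and uses an electrophile that is activated below the threshold for benzylic ether ionisation. It trades late-stage convergence for a key step that cannot erode stereochemistry.

Key step: step 11

Assumption: natural (S)-liquiritigenin (1) is used in high enantiomeric purity, and 3,5-bis(benzyloxy)phenol (4) is taken as a purchasable phloroglucinol derivative.

## Route

Step 1
Reactants: 1 (S)-liquiritigenin
Product: 2 (2S)-7-(benzyloxy)-2-[4-(benzyloxy)phenyl]chroman-4-one
Conditions: BnOH, PPh3, DIAD, THF, 0 °C → rt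
Reagents that add atoms: benzyl alcohol, OCc1ccccc1
Why: Mitsunobu O-benzylation; both phenols are acidic enough to protonate the betaine and are alkylated by the benzyloxyphosphonium ion. The neutral conditions avoid the base-induced retro-oxa-Michael opening to the chalcone that would racemise C2, so the (S) centre of 1 is carried over.

Step 2
Reactants: 2 (2S)-7-(benzyloxy)-2-[4-(benzyloxy)phenyl]chroman-4-one
Product: 3 (2S)-7-(benzyloxy)-2-[4-(benzyloxy)phenyl]-2H-chromen-4-yl trifluoromethanesulfonate
Conditions: Tf2O, 2,6-di-tert-butyl-4-methylpyridine, CH2Cl2, 0 °C → rt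
Reagents that add atoms: trifluoromethanesulfonic anhydride, O=S(=O)(OS(=O)(=O)C(F)(F)F)C(F)(F)F
Why: Enol triflate formation; the anhydride O-sulfonylates the electron-rich aryl ketone and the hindered pyridine removes a C3 proton from the resulting oxocarbenium ion, so no free enolate and no E1cB cleavage of the C2–O1 bond is involved. C2 is not touched.

Step 3
Reactants: 4 3,5-bis(benzyloxy)phenol
Product: 5 1,3-bis(benzyloxy)-5-(methoxymethoxy)benzene
Conditions: MOMCl, iPr2NEt, CH2Cl2, 0 °C → rt
Reagents that add atoms: chloromethyl methyl ether, COCCl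
Why: Standard O-alkylation of a phenol to its methoxymethyl acetal. The acetal serves as the directing group for step 4 and is the one ring-D protecting group that can later be removed without touching benzyl ethers.

Step 4
Reactants: 5 1,3-bis(benzyloxy)-5-(methoxymethoxy)benzene; 3 (2S)-7-(benzyloxy)-2-[4-(benzyloxy)phenyl]-2H-chromen-4-yl trifluoromethanesulfonate
Product: 8 (2S)-4-[2,4-bis(benzyloxy)-6-(methoxymethoxy)phenyl]-7-(benzyloxy)-2-[4-(benzyloxy)phenyl]-2H-chromene, via aryllithium 6 (not isolated), via arylzinc chloride 7 (not isolated)
Conditions: n-BuLi, THF, −20 → 0 °C; ZnCl2, THF, 0 °C → rt; then 3, Pd(OAc)2 (5 mol %), SPhos (10 mol %), THF, rt → 45 °C, dark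
Reagents that add atoms: none
Why: Directed ortho-metalation followed by Negishi cross-coupling; the acetal oxygens chelate lithium and direct deprotonation to the adjacent carbon, which is also flanked by a benzyloxy group, and the two positions ortho to the acetal are equivalent, so a single aryllithium should form. Transmetalation to zinc gives a nucleophile that tolerates the triflate, and the bulky biaryl phosphine allows coupling of a di-ortho-substituted arylzinc with an alkenyl triflate; C2 is remote from the reacting carbon, and the 2H-chromene is kept cool and away from light to suppress electrocyclic ring opening.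

Step 5
Reactants: 8 (2S)-4-[2,4-bis(benzyloxy)-6-(methoxymethoxy)phenyl]-7-(benzyloxy)-2-[4-(benzyloxy)phenyl]-2H-chromene
Product: 9 (2S,4S)-4-[2,4-bis(benzyloxy)-6-(methoxymethoxy)phenyl]-7-(benzyloxy)-2-[4-(benzyloxy)phenyl]chroman
Conditions: Et3SiH (3 equiv), CF3CO2H (3 equiv), CH2Cl2, −40 → −10 °C
Reagents that add atoms: none
Why: Ionic hydrogenation; protonation of the electron-rich 1,1-diaryl alkene at C3 gives a C4 carbocation stabilised by rings A and D, and the silane transfers hydride to it. With the 2-aryl group equatorial on the half-chair cation, hydride should add along the axial trajectory anti to the pseudo-axial C3–H, placing H4 cis to H2 and ring D equatorial, which is the 2,4-cis (4S) flavan and also the more stable diastereomer. Few equivalents of acid at low temperature are used so that neither the acetal nor the C2–O1 benzylic ether is ionised.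

Step 6
Reactants: 9 (2S,4S)-4-[2,4-bis(benzyloxy)-6-(methoxymethoxy)phenyl]-7-(benzyloxy)-2-[4-(benzyloxy)phenyl]chroman
Product: 10 3,5-bis(benzyloxy)-2-[(2S,4S)-7-(benzyloxy)-2-[4-(benzyloxy)phenyl]chroman-4-yl]phenol
Conditions: aq. HCl (3 M), MeOH/THF, 40 °C
Reagents that add atoms: none
Why: Acid-catalysed acetal exchange with methanol releases the phenol. Benzyl ethers are inert, and dilute acid at this temperature is well below what is needed to ionise the C2–O1 bond, so both stereocentres are kept.

Step 7
Reactants: 11 4-hydroxybenzaldehyde
Product: 12 4-formylphenyl pivalate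
Conditions: PivCl, Et3N, DMAP (cat.), CH2Cl2, 0 °C → rt
Reagents that add atoms: pivaloyl chloride, CC(C)(C)C(Cl)=O
Why: Acylation of the phenol with nucleophilic catalysis. The pivalate lowers the donor strength of ring E, which later suppresses ionisation at the benzylic carbon, and it is hindered enough to survive the Grignard, titanium and Mitsunobu steps.

Step 8
Reactants: 12 4-formylphenyl pivalate
Product: 13 rac-4-(1-hydroxyprop-2-en-1-yl)phenyl pivalate
Conditions: CH2=CHMgBr, THF, −78 °C
Reagents that add atoms: vinylmagnesium bromide, C=C[Mg]Br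
Why: Grignard 1,2-addition; at −78 °C the aldehyde reacts far faster than the hindered aryl ester. The racemic carbinol is the substrate for the resolution in step 9.

Step 9
Reactants: 13 rac-4-(1-hydroxyprop-2-en-1-yl)phenyl pivalate
Product: 14 4-[(S)-hydroxy[(2R)-oxiran-2-yl]methyl]phenyl pivalate
Conditions: Ti(OiPr)4 (0.15 equiv), L-(+)-diisopropyl tartrate (0.2 equiv), t-BuOOH (0.45 equiv), 4 Å MS, CH2Cl2, −20 °C
Reagents that add atoms: tert-butyl hydroperoxide, CC(C)(C)OO
Why: Sharpless asymmetric epoxidation run as a kinetic resolution; with the L-(+)-tartrate the (R)-enantiomer of 13 should be epoxidised much faster, on the alkene face that gives the erythro (anti) epoxy alcohol, so the reagent sets the oxirane carbon as (R) and selects the carbinol that is (S) in 14 (the descriptor changes only because the oxirane carbon outranks aryl). Stopping below half conversion leaves (S)-13 unreacted, and it is separated.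

Step 10
Reactants: 10 3,5-bis(benzyloxy)-2-[(2S,4S)-7-(benzyloxy)-2-[4-(benzyloxy)phenyl]chroman-4-yl]phenol; 14 4-[(S)-hydroxy[(2R)-oxiran-2-yl]methyl]phenyl pivalate
Product: 15 4-[(R)-{3,5-bis(benzyloxy)-2-[(2S,4S)-7-(benzyloxy)-2-[4-(benzyloxy)phenyl]chroman-4-yl]phenoxy}[(2R)-oxiran-2-yl]methyl]phenyl pivalate
Conditions: PPh3, DIAD, toluene, 0 °C → rt
Reagents that add atoms: none
Why: Mitsunobu etherification; the phenoxide of 10 displaces the oxyphosphonium group of activated 14 by SN2 with inversion, turning the (S) carbinol into the (R) aryl ether, which is the C2' configuration, while the epoxide is a spectator. The pivalate and the adjacent oxirane both disfavour ionisation at the benzylic carbon, which should keep the substitution stereospecific; material from any minor enantiomer of 14 is a diastereomer of 15 and is removed by chromatography.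

Step 11
Reactants: 15 4-[(R)-{3,5-bis(benzyloxy)-2-[(2S,4S)-7-(benzyloxy)-2-[4-(benzyloxy)phenyl]chroman-4-yl]phenoxy}[(2R)-oxiran-2-yl]methyl]phenyl pivalate
Product: 16 4-[(2R,3R)-5,7-bis(benzyloxy)-8-[(2S,4S)-7-(benzyloxy)-2-[4-(benzyloxy)phenyl]chroman-4-yl]-3-hydroxychroman-2-yl]phenyl pivalate
Conditions: BF3·OEt2 (0.3 equiv), CH2Cl2 (0.005 M), −78 → −40 °C
Reagents that add atoms: none
Why: The Lewis acid coordinates the oxirane oxygen and polarises the C4'–O bond; the ring-D carbon ortho to O1' (the future C4a'), which is also ortho and para to the two benzyloxy groups, attacks the terminal CH2 in an SN2-like opening, and proton loss restores the arene and leaves the C3' hydroxyl. The closest known reaction type is the Lewis-acid-promoted intramolecular Friedel–Crafts epoxy-arene cyclisation of electron-rich aryl glycidyl ethers to chroman-3-ols. Ring F closes in the 6-endo mode, with both oxirane carbons in the new ring; the 5-exo path at the internal carbon would need attack at the more hindered, inductively deactivated carbon through a strained geometry leading to a dihydrobenzofuran, and is not expected. No stereocentre is created: C3' keeps its C–O bond and hence its (R) configuration, C2' is not involved, and C2 and C4 are remote. Regioselectivity on ring D is secured by the substrate, because C8' is substituted and C6' cannot reach the epoxide, so C4a' is the only carbon that can close a ring, and the ether side chain should turn away from the bulky C8' group and thus toward C4a'. The step needs chemoselectivity: epoxide activation must outrun heterolysis of the two benzylic aryl ether bonds, which at C2' is secured by the pivalate on ring E and the adjacent oxirane, and at C2–O1 of the upper unit by the low temperature and the substoichiometric Lewis acid. High dilution suppresses intermolecular alkylation.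

Step 12
Reactants: 16 4-[(2R,3R)-5,7-bis(benzyloxy)-8-[(2S,4S)-7-(benzyloxy)-2-[4-(benzyloxy)phenyl]chroman-4-yl]-3-hydroxychroman-2-yl]phenyl pivalate
Product: 17 (2R,3R)-5,7-bis(benzyloxy)-8-[(2S,4S)-7-(benzyloxy)-2-[4-(benzyloxy)phenyl]chroman-4-yl]-2-(4-hydroxyphenyl)chroman-3-ol
Conditions: K2CO3 (0.5 equiv), MeOH/THF, rt
Reagents that add atoms: none
Why: Base-catalysed transesterification of the aryl pivalate with methanol. Benzyl ethers, the secondary alcohol and all four stereocentres are inert, and the ester is removed while the other phenols are still masked, so the free polyphenol is never exposed to base.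

Step 13
Reactants: 17 (2R,3R)-5,7-bis(benzyloxy)-8-[(2S,4S)-7-(benzyloxy)-2-[4-(benzyloxy)phenyl]chroman-4-yl]-2-(4-hydroxyphenyl)chroman-3-ol
Product: 18 (2R,3R)-8-[(2S,4S)-7-hydroxy-2-(4-hydroxyphenyl)chroman-4-yl]-2-(4-hydroxyphenyl)chroman-3,5,7-triol
Conditions: H2 (1 atm), Pd(OH)2/C, THF/MeOH, rt
Reagents that add atoms: none
Why: Hydrogenolysis of the four benzyl aryl ethers under neutral conditions. The cyclic C2–O1 and C2'–O1' bonds and the C4–C8' bond should not be cleaved under these mild conditions, and no stereocentre is touched, so the product is the target.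

## Compound list

1 | (S)-liquiritigenin | Oc1ccc([C@@H]2CC(=O)c3ccc(O)cc3O2)cc1 | starting material
2 | (2S)-7-(benzyloxy)-2-[4-(benzyloxy)phenyl]chroman-4-one | c1ccccc1COc1ccc([C@@H]2CC(=O)c3ccc(OCc4ccccc4)cc3O2)cc1 | intermediate
3 | (2S)-7-(benzyloxy)-2-[4-(benzyloxy)phenyl]-2H-chromen-4-yl trifluoromethanesulfonate | c1ccccc1COc1ccc([C@@H]2C=C(OS(=O)(=O)C(F)(F)F)c3ccc(OCc4ccccc4)cc3O2)cc1 | intermediate
4 | 3,5-bis(benzyloxy)phenol | Oc1cc(OCc2ccccc2)cc(OCc2ccccc2)c1 | starting material
5 | 1,3-bis(benzyloxy)-5-(methoxymethoxy)benzene | COCOc1cc(OCc2ccccc2)cc(OCc2ccccc2)c1 | intermediate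
6 | [2,4-bis(benzyloxy)-6-(methoxymethoxy)phenyl]lithium | [Li]c1c(OCOC)cc(OCc2ccccc2)cc1OCc1ccccc1 | intermediate
7 | [2,4-bis(benzyloxy)-6-(methoxymethoxy)phenyl]zinc chloride | Cl[Zn]c1c(OCOC)cc(OCc2ccccc2)cc1OCc1ccccc1 | intermediate
8 | (2S)-4-[2,4-bis(benzyloxy)-6-(methoxymethoxy)phenyl]-7-(benzyloxy)-2-[4-(benzyloxy)phenyl]-2H-chromene | c1ccccc1COc1ccc([C@@H]2C=C(c3c(OCOC)cc(OCc4ccccc4)cc3OCc3ccccc3)c3ccc(OCc4ccccc4)cc3O2)cc1 | intermediate
9 | (2S,4S)-4-[2,4-bis(benzyloxy)-6-(methoxymethoxy)phenyl]-7-(benzyloxy)-2-[4-(benzyloxy)phenyl]chroman | c1ccccc1COc1ccc([C@@H]2C[C@H](c3c(OCOC)cc(OCc4ccccc4)cc3OCc3ccccc3)c3ccc(OCc4ccccc4)cc3O2)cc1 | intermediate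
10 | 3,5-bis(benzyloxy)-2-[(2S,4S)-7-(benzyloxy)-2-[4-(benzyloxy)phenyl]chroman-4-yl]phenol | c1ccccc1COc1ccc([C@@H]2C[C@H](c3c(O)cc(OCc4ccccc4)cc3OCc3ccccc3)c3ccc(OCc4ccccc4)cc3O2)cc1 | intermediate
11 | 4-hydroxybenzaldehyde | O=Cc1ccc(O)cc1 | starting material
12 | 4-formylphenyl pivalate | O=Cc1ccc(OC(=O)C(C)(C)C)cc1 | intermediate
13 | rac-4-(1-hydroxyprop-2-en-1-yl)phenyl pivalate | C=CC(O)c1ccc(OC(=O)C(C)(C)C)cc1 | intermediate
14 | 4-[(S)-hydroxy[(2R)-oxiran-2-yl]methyl]phenyl pivalate | O[C@@H](c1ccc(OC(=O)C(C)(C)C)cc1)[C@H]1CO1 | intermediate
15 | 4-[(R)-{3,5-bis(benzyloxy)-2-[(2S,4S)-7-(benzyloxy)-2-[4-(benzyloxy)phenyl]chroman-4-yl]phenoxy}[(2R)-oxiran-2-yl]methyl]phenyl pivalate | c1ccccc1COc1ccc([C@@H]2C[C@H](c3c(OCc4ccccc4)cc(OCc4ccccc4)cc3O[C@H](c5ccc(OC(=O)C(C)(C)C)cc5)[C@H]6CO6)c7ccc(OCc8ccccc8)cc7O2)cc1 | intermediate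
16 | 4-[(2R,3R)-5,7-bis(benzyloxy)-8-[(2S,4S)-7-(benzyloxy)-2-[4-(benzyloxy)phenyl]chroman-4-yl]-3-hydroxychroman-2-yl]phenyl pivalate | c1ccccc1COc1ccc([C@@H]2C[C@H](c3c(OCc4ccccc4)cc(OCc4ccccc4)c5c3O[C@H](c6ccc(OC(=O)C(C)(C)C)cc6)[C@H](O)C5)c7ccc(OCc8ccccc8)cc7O2)cc1 | intermediate
17 | (2R,3R)-5,7-bis(benzyloxy)-8-[(2S,4S)-7-(benzyloxy)-2-[4-(benzyloxy)phenyl]chroman-4-yl]-2-(4-hydroxyphenyl)chroman-3-ol | c1ccccc1COc1ccc([C@@H]2C[C@H](c3c(OCc4ccccc4)cc(OCc4ccccc4)c5c3O[C@H](c6ccc(O)cc6)[C@H](O)C5)c7ccc(OCc8ccccc8)cc7O2)cc1 | intermediate
18 | (2R,3R)-8-[(2S,4S)-7-hydroxy-2-(4-hydroxyphenyl)chroman-4-yl]-2-(4-hydroxyphenyl)chroman-3,5,7-triol (CNP0254623.1) | Oc1ccc([C@@H]2C[C@H](c3c(O)cc(O)c4c3O[C@H](c3ccc(O)cc3)[C@H](O)C4)c3ccc(O)cc3O2)cc1 | target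

## Step count and least certain steps

Total step count: 13. Longest linear sequence: 9 steps (steps 1, 2, 4, 5, 6, 10, 11, 12, 13, from 1). The branch from 4 joins at step 4 and the branch from 11 (steps 7–9) joins at step 10.

**Step 11 (key step).** What may go wrong: heterolysis of a benzylic C–O bond (C2'–O1', or C2–O1 of the upper unit) may compete with epoxide opening. The ring closure may also be slow because the C8' substituent crowds the conformation in which the side chain lies over C4a'; hydride shift in the activated epoxide (Meinwald rearrangement) or intermolecular alkylation would then take over.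

Fallback: ring F is closed before the upper unit is present, and the upper unit is attached afterwards. Setting out from 4 and 14, Mitsunobu etherification (PPh3, DIAD) gives 4-[(R)-[3,5-bis(benzyloxy)phenoxy][(2R)-oxiran-2-yl]methyl]phenyl pivalate F1, in which both ortho positions are equivalent and no acid-labile flavan is present. BF3·OEt2 at low temperature closes it to 4-[(2R,3R)-5,7-bis(benzyloxy)-3-hydroxychroman-2-yl]phenyl pivalate F2. NBS should brominate C8, the more nucleophilic free position of a 5,7-dibenzyloxyflavan, to give 4-[(2R,3R)-5,7-bis(benzyloxy)-8-bromo-3-hydroxychroman-2-yl]phenyl pivalate F3. Separately, triflate 3 is borylated (bis(pinacolato)diboron, PdCl2(dppf), KOPh) to (2S)-7-(benzyloxy)-2-[4-(benzyloxy)phenyl]-4-(4,4,5,5-tetramethyl-1,3,2-dioxaborolan-2-yl)-2H-chromene F4. Suzuki–Miyaura coupling of F3 with F4 (Pd(OAc)2, SPhos, K3PO4) gives 4-[(2R,3R)-5,7-bis(benzyloxy)-8-[(2S)-7-(benzyloxy)-2-[4-(benzyloxy)phenyl]-2H-chromen-4-yl]-3-hydroxychroman-2-yl]phenyl pivalate F5. Ionic hydrogenation under the conditions of step 5 sets C4 as before and comes back to the route at 16.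

**Step 10.** What may go wrong: the SN2 displacement may be slow at a congested secondary benzylic centre with an ortho-substituted phenol, so the betaine consumes the alcohol in side reactions, or partial ionisation erodes the configuration.

Fallback: a Williamson-type displacement with a smaller leaving group. Setting out from 14, MsCl and Et3N at −20 °C give 4-[(S)-[(methylsulfonyl)oxy][(2R)-oxiran-2-yl]methyl]phenyl pivalate F6, which is treated directly with the caesium salt of 10 (Cs2CO3, DMF, 0 °C → rt). SN2 with inversion comes back to the route at 15.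

**Step 4.** What may go wrong: deprotonation of a benzylic CH2 of the benzyl ethers, or lithiation between the two benzyloxy groups, may compete with the acetal-directed lithiation. The di-ortho-substituted arylzinc may also couple slowly, with loss of the triflate by reduction or hydrolysis.

Fallback: 1,2-addition instead of cross-coupling. Setting out from 5 and 2, aryllithium 6 (generated as in step 4) is added to ketone 2 in the presence of LaCl3·2LiCl at −78 °C, which suppresses enolisation. This gives (2S)-4-[2,4-bis(benzyloxy)-6-(methoxymethoxy)phenyl]-7-(benzyloxy)-2-[4-(benzyloxy)phenyl]chroman-4-ol F7 as a mixture of C4 epimers. Under the conditions of step 5 it ionises to the same C4 cation and is reduced, coming back to the route at 9.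

**Step 5.** What may go wrong: the facial selectivity of hydride transfer may be insufficient, or acid may open ring C at C2–O1 with hydride capture of the open cation.

Fallback: neutral catalytic hydrogenation. Setting out from 8, H2 with [Ir(cod)(PCy3)(py)]PF6 in CH2Cl2 reduces hindered trisubstituted alkenes without hydrogenolysing benzyl ethers. Syn addition from the face opposite the 2-aryl group should give the cis product and comes back to the route at 9. No new compound is made.

**Step 9.** What may go wrong: a modest selectivity factor would limit the enantiomeric purity of 14, because in a kinetic resolution the product is less pure than the recovered alcohol.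

Fallback: resolution on the substrate side followed by a matched epoxidation. Setting out from 13, the same titanium system with D-(−)-diisopropyl tartrate, run past half conversion, leaves 4-[(1R)-1-hydroxyprop-2-en-1-yl]phenyl pivalate F8 in high enantiomeric purity. The (S)-enantiomer is consumed as 4-[(R)-hydroxy[(2S)-oxiran-2-yl]methyl]phenyl pivalate F9, which is discarded. Complete epoxidation of F8 with the L-(+)-tartrate system and excess t-BuOOH then comes back to the route at 14.

## Further compounds

F1 | step 11 | 4-[(R)-[3,5-bis(benzyloxy)phenoxy][(2R)-oxiran-2-yl]methyl]phenyl pivalate | c1ccccc1COc1cc(OCc2ccccc2)cc(O[C@H](c2ccc(OC(=O)C(C)(C)C)cc2)[C@H]2CO2)c1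
F2 | step 11 | 4-[(2R,3R)-5,7-bis(benzyloxy)-3-hydroxychroman-2-yl]phenyl pivalate | c1ccccc1COc1cc(OCc2ccccc2)c2c(c1)O[C@H](c1ccc(OC(=O)C(C)(C)C)cc1)[C@H](O)C2
F3 | step 11 | 4-[(2R,3R)-5,7-bis(benzyloxy)-8-bromo-3-hydroxychroman-2-yl]phenyl pivalate | c1ccccc1COc1cc(OCc2ccccc2)c2c(c1Br)O[C@H](c1ccc(OC(=O)C(C)(C)C)cc1)[C@H](O)C2
F4 | step 11 | (2S)-7-(benzyloxy)-2-[4-(benzyloxy)phenyl]-4-(4,4,5,5-tetramethyl-1,3,2-dioxaborolan-2-yl)-2H-chromene | c1ccccc1COc1ccc([C@@H]2C=C(B3OC(C)(C)C(C)(C)O3)c3ccc(OCc4ccccc4)cc3O2)cc1
F5 | step 11 | 4-[(2R,3R)-5,7-bis(benzyloxy)-8-[(2S)-7-(benzyloxy)-2-[4-(benzyloxy)phenyl]-2H-chromen-4-yl]-3-hydroxychroman-2-yl]phenyl pivalate | c1ccccc1COc1ccc([C@@H]2C=C(c3c(OCc4ccccc4)cc(OCc4ccccc4)c5c3O[C@H](c6ccc(OC(=O)C(C)(C)C)cc6)[C@H](O)C5)c7ccc(OCc8ccccc8)cc7O2)cc1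
F6 | step 10 | 4-[(S)-[(methylsulfonyl)oxy][(2R)-oxiran-2-yl]methyl]phenyl pivalate | CS(=O)(=O)O[C@@H](c1ccc(OC(=O)C(C)(C)C)cc1)[C@H]1CO1
F7 | step 4 | (2S)-4-[2,4-bis(benzyloxy)-6-(methoxymethoxy)phenyl]-7-(benzyloxy)-2-[4-(benzyloxy)phenyl]chroman-4-ol (C4 epimers) | c1ccccc1COc1ccc([C@@H]2CC(O)(c3c(OCOC)cc(OCc4ccccc4)cc3OCc3ccccc3)c3ccc(OCc4ccccc4)cc3O2)cc1
F0 | step 5 | none | none
F8 | step 9 | 4-[(1R)-1-hydroxyprop-2-en-1-yl]phenyl pivalate | O[C@@H](c1ccc(OC(=O)C(C)(C)C)cc1)C=C
F9 | step 9 | 4-[(R)-hydroxy[(2S)-oxiran-2-yl]methyl]phenyl pivalate | O[C@H](c1ccc(OC(=O)C(C)(C)C)cc1)[C@@H]1CO1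
A1 | alternative 1 | 5-(benzyloxy)-2-[(2S,4S)-7-(benzyloxy)-2-[4-(benzyloxy)phenyl]chroman-4-yl]-3-[(triisopropylsilyl)oxy]phenol | c6ccccc6COc1ccc([C@@H]2C[C@H](c3c(O[Si](C(C)C)(C(C)C)C(C)C)cc(OCc5ccccc5)cc3O)c3ccc(OCc5ccccc5)cc3O2)cc1
A2 | alternative 1 | 3-(benzyloxy)cyclobut-2-en-1-one | O=C1CC(OCc2ccccc2)=C1
A3 | alternative 1 | (2S,4R)-7-(benzyloxy)-2-[4-(benzyloxy)phenyl]-4-{[(triisopropylsilyl)oxy]ethynyl}chroman | c1ccccc1COc1ccc([C@@H]2C[C@H](C#CO[Si](C(C)C)(C(C)C)C(C)C)c3ccc(OCc4ccccc4)cc3O2)cc1
A4 | alternative 2 | (2R,3R)-5,7-bis(benzyloxy)-8-[(2S,4S)-7-(benzyloxy)-2-[4-(benzyloxy)phenyl]chroman-4-yl]-2-[4-(benzyloxy)phenyl]-3-[(tert-butyldimethylsilyl)oxy]chroman | c6ccccc6COc1ccc([C@@H]2C[C@H](c3c(OCc5ccccc5)cc(OCc5ccccc5)c4c3O[C@H](c3ccc(OCc5ccccc5)cc3)[C@H](O[Si](C)(C)C(C)(C)C)C4)c3ccc(OCc5ccccc5)cc3O2)cc1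
A5 | alternative 2 | 1-(benzyloxy)-4-vinylbenzene | C=Cc1ccc(OCc2ccccc2)cc1
A6 | alternative 2 | [4-(benzyloxy)-2-hydroxyphenyl]{(2R,3R)-5,7-bis(benzyloxy)-2-[4-(benzyloxy)phenyl]-3-[(tert-butyldimethylsilyl)oxy]chroman-8-yl}methanol (carbinol epimers) | OC(c1ccc(OCc2ccccc2)cc1O)c1c(OCc2ccccc2)cc(OCc2ccccc2)c2c1O[C@H](c1ccc(OCc3ccccc3)cc1)[C@H](O[Si](C)(C)C(C)(C)C)C2
A7 | alternative 3 | (2R,3R)-5,7-bis(benzyloxy)-8-[(2S,4S)-7-(benzyloxy)-2-[4-(benzyloxy)phenyl]chroman-4-yl]-2-[4-(benzyloxy)phenyl]chroman-3-yl acetate | c6ccccc6COc1ccc([C@@H]2C[C@H](c3c(OCc5ccccc5)cc(OCc5ccccc5)c4c3O[C@H](c3ccc(OCc5ccccc5)cc3)[C@H](OC(C)=O)C4)c3ccc(OCc5ccccc5)cc3O2)cc1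
A8 | alternative 3 | (2R,3R)-5,7-bis(benzyloxy)-2-[4-(benzyloxy)phenyl]-8-{(3S)-3-[3-(benzyloxy)phenoxy]-3-[4-(benzyloxy)phenyl]-1-hydroxypropyl}chroman-3-yl acetate (carbinol epimers) | OC(C[C@H](Oc1cccc(OCc2ccccc2)c1)c1ccc(OCc2ccccc2)cc1)c1c(OCc2ccccc2)cc(OCc2ccccc2)c2c1O[C@H](c1ccc(OCc3ccccc3)cc1)[C@H](OC(C)=O)C2
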